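The route rests on reading the 1,5-dialdehyde centred on C4 (CH2CHO on C4 and the formyl group on alkene carbon C5) as the open form of a 2-ethoxy-3,4-dihydro-2H-pyran: the acetal carbon stores CH2CHO and the enol ether stores the C5 formyl. One catalytic asymmetric inverse-demand oxa-Diels–Alder reaction between the enal part of a (2E,4E)-dienal and ethyl vinyl ether closes this ring, forms the C4–CH2 and O–C(acetal) bonds and fixes C4. The dienal already carries the protected ketone chain and an allylic silyl ether on its remote trisubstituted alkene, the handle for C3; the enol ether carbon C5 later takes up the furanone.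

Key step: step 6

Numbering: target carbons C3 (bears CO2H), C4 (bears CH2CHO) and C5 (formyl-bearing alkene carbon) keep these labels throughout; ring positions are written "pyran C2" to "pyran C6".
Assumption: both antipodes of the chromium catalyst ligand are available, and the one that adds the vinyl ether to the required face of C4 is chosen in a test run; the target is taken as the open-chain form drawn.
Design remarks: (2R,4S)-13 carries the C4 configuration of 28 (checked atom by atom). C3 is brought to the acid level before the furanone is attached, so that no oxidant meets the acid-labile lactol and the last step needs only aqueous acid.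

Step 1
Reactants: 1 but-2-yne-1,4-diol
Product: 2 4-[(tert-butyldimethylsilyl)oxy]but-2-yn-1-ol
Conditions: NaH (1.0 equiv), THF, 0 °C; TBSCl (1.0 equiv), rt
Reagents that add atoms: tert-butyldimethylsilyl chloride, CC(C)(C)[Si](C)(C)Cl
Why: O-silylation of the monosodium alkoxide, which forms with one equivalent of NaH and is trapped by TBSCl before a second deprotonation, should give the mono-ether of the symmetric diol (Williamson-type silylation; no stereocentre).

Step 2
Reactants: 2 4-[(tert-butyldimethylsilyl)oxy]but-2-yn-1-ol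
Product: 4 (Z)-4-[(tert-butyldimethylsilyl)oxy]-3-iodobut-2-en-1-ol, via alkenylaluminate 3 (not isolated)
Conditions: NaAlH2(OCH2CH2OMe)2, THF, 0 °C; then I2, −78 °C → 0 °C
Reagents that add atoms: iodine, II
Why: Hydroxyl-directed trans-hydroalumination places aluminium on the alkyne carbon remote from the alkoxide in a five-membered aluminate, and iodinolysis of the C–Al bond with retention should give the (Z)-3-iodo allylic alcohol (hydroalumination–iodination).

Step 3
Reactants: 4 (Z)-4-[(tert-butyldimethylsilyl)oxy]-3-iodobut-2-en-1-ol; 5 2-(3-chloropropyl)-2-methyl-1,3-dioxolane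
Product: 8 (E)-3-{[(tert-butyldimethylsilyl)oxy]methyl}-6-(2-methyl-1,3-dioxolan-2-yl)hex-2-en-1-ol, via Grignard reagent 6 (not isolated), via alkylzinc chloride 7 (not isolated)
Conditions: 5, Mg, THF, 60 °C; ZnCl2, 0 °C; then 4, PdCl2(dppf) (5 mol %), THF, rt → 45 °C
Reagents that add atoms: none
Why: Negishi sp3–sp2 cross-coupling of the alkylzinc chloride with the alkenyl iodide proceeds with retention of alkene geometry, the bidentate dppf ligand suppressing β-hydride elimination and the free hydroxyl being tolerated because protonolysis of alkylzinc halides is slower than coupling.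

Step 4
Reactants: 8 (E)-3-{[(tert-butyldimethylsilyl)oxy]methyl}-6-(2-methyl-1,3-dioxolan-2-yl)hex-2-en-1-ol
Product: 9 (E)-3-{[(tert-butyldimethylsilyl)oxy]methyl}-6-(2-methyl-1,3-dioxolan-2-yl)hex-2-enal
Conditions: MnO2 (15 equiv), CH2Cl2, rt
Reagents that add atoms: none
Why: MnO2 oxidises only the allylic primary alcohol to the enal under neutral conditions that leave silyl ether, ketal and alkene geometry untouched (allylic oxidation).

Step 5
Reactants: 9 (E)-3-{[(tert-butyldimethylsilyl)oxy]methyl}-6-(2-methyl-1,3-dioxolan-2-yl)hex-2-enal; 10 (triphenylphosphoranylidene)acetaldehyde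
Product: 11 (2E,4E)-5-{[(tert-butyldimethylsilyl)oxy]methyl}-8-(2-methyl-1,3-dioxolan-2-yl)octa-2,4-dienal
Conditions: toluene, 80 °C
Reagents that add atoms: none
Why: Wittig olefination with the stabilised formylmethylene ylide should give the (E)-configured two-carbon extension, the less electrophilic dienal product resisting a second homologation.

Step 6
Reactants: 11 (2E,4E)-5-{[(tert-butyldimethylsilyl)oxy]methyl}-8-(2-methyl-1,3-dioxolan-2-yl)octa-2,4-dienal; 12 ethyl vinyl ether
Product: 13 tert-butyl{[(E)-2-{[(2R,4S)-2-ethoxy-3,4-dihydro-2H-pyran-4-yl]methylidene}-5-(2-methyl-1,3-dioxolan-2-yl)pentyl]oxy}dimethylsilane (cis-2,4-disubstituted pyran)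
Conditions: CrCl(L) (5 mol %), 4 Å MS, 12 (10 equiv, neat), rt, 48 h; L = dianion of the Schiff base from 3-(1-adamantyl)-5-methylsalicylaldehyde and cis-1-amino-2-indanol (antipode giving (2R,4S)-13)
Reagents that add atoms: none
Why: The Lewis-acidic trivalent chromium centre binds the aldehyde oxygen of 11 and lowers the LUMO of the 1-oxadiene O=C1–C2=C3, which combines with the electron-rich alkene of 12 in a concerted, asynchronous inverse-electron-demand hetero-Diels–Alder reaction. The closest known reaction is the cycloaddition of β-substituted α,β-unsaturated aldehydes with ethyl vinyl ether under the same tridentate Schiff-base CrCl(L) complexes; here the β-substituent is an alkenyl group. The single new ring, the six-membered 3,4-dihydro-2H-pyran, is closed by intermolecular [4+2] cycloaddition, which forms the C4–CH2 bond and the O–C(acetal) bond in one event. C4 is set by the catalyst, whose chiral pocket exposes one face of the coordinated oxadiene, and the acetal carbon is set relative to C4 by the endo transition state, which places ethoxy cis to the C4 substituent. The step needs periselectivity for the oxadiene over the carbon diene C2=C3–C4=C5: only the oxadiene is activated by coordination at oxygen, and the alkyl chain that sits cis to the diene on C5 disfavours the s-cis conformer an all-carbon cycloaddition would require. The distal trisubstituted alkene stays outside the pericyclic array and keeps its E geometry and its silyl ether.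

Step 7
Reactants: 13 tert-butyl{[(E)-2-{[(2R,4S)-2-ethoxy-3,4-dihydro-2H-pyran-4-yl]methylidene}-5-(2-methyl-1,3-dioxolan-2-yl)pentyl]oxy}dimethylsilane
Product: 14 (E)-2-{[(2R,4S)-2-ethoxy-3,4-dihydro-2H-pyran-4-yl]methylidene}-5-(2-methyl-1,3-dioxolan-2-yl)pentan-1-ol
Conditions: TBAF, THF, 0 °C → rt
Reagents that add atoms: none
Why: Fluoride cleaves the primary TBS ether while acetal, enol ether and ketal are inert to the basic medium (desilylation).

Step 8
Reactants: 14 (E)-2-{[(2R,4S)-2-ethoxy-3,4-dihydro-2H-pyran-4-yl]methylidene}-5-(2-methyl-1,3-dioxolan-2-yl)pentan-1-ol; 15 tributyl(iodomethyl)stannane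
Product: 16 tributyl({[(E)-2-{[(2R,4S)-2-ethoxy-3,4-dihydro-2H-pyran-4-yl]methylidene}-5-(2-methyl-1,3-dioxolan-2-yl)pentyl]oxy}methyl)stannane
Conditions: KH, THF, 0 °C; 15, rt
Reagents that add atoms: none
Why: Williamson etherification of the potassium alkoxide with the reactive iodomethylstannane installs the tin handle for the Wittig–Still rearrangement.

Step 9
Reactants: 16 tributyl({[(E)-2-{[(2R,4S)-2-ethoxy-3,4-dihydro-2H-pyran-4-yl]methylidene}-5-(2-methyl-1,3-dioxolan-2-yl)pentyl]oxy}methyl)stannane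
Product: 19 {[(2R)-2-[(2R,4S)-2-ethoxy-3,4-dihydro-2H-pyran-4-yl]-3-methylidene-6-(2-methyl-1,3-dioxolan-2-yl)hexyl]oxy}triethylsilane, via alkoxymethyllithium 17 (not isolated), via lithium alkoxide 18 (not isolated)
Conditions: n-BuLi (1.3 equiv), THF, −78 °C; then Et3SiCl, −78 → 0 °C
Reagents that add atoms: chlorotriethylsilane, CC[Si](Cl)(CC)CC
Why: Tin–lithium exchange gives an unstabilised α-alkoxy carbanion that undergoes the Wittig–Still [2,3]-sigmatropic shift, forming the C3–CH2O bond and the exo-methylene; C3 is set by 1,2-induction from C4, allylic 1,3-strain holding C4–H in the alkene plane so that the carbanion should bond to the face remote from the pyran C3 methylene, and the alkoxide is silylated in the same flask.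

Step 10
Reactants: 19 {[(2R)-2-[(2R,4S)-2-ethoxy-3,4-dihydro-2H-pyran-4-yl]-3-methylidene-6-(2-methyl-1,3-dioxolan-2-yl)hexyl]oxy}triethylsilane
Product: 21 {[(2R)-2-[(2R,4S)-5-bromo-2-ethoxy-3,4-dihydro-2H-pyran-4-yl]-3-methylidene-6-(2-methyl-1,3-dioxolan-2-yl)hexyl]oxy}triethylsilane, via trans-dibromide 20 (not isolated)
Conditions: Br2 (1.0 equiv), CH2Cl2, −78 °C; then DBU, −78 °C → rt
Reagents that add atoms: bromine, BrBr
Why: Bromine adds to the enol ether, by far the most nucleophilic alkene present, and DBU-induced loss of HBr through the anomeric bromide restores the enol ether with bromine on C5 (bromination–dehydrobromination).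

Step 11
Reactants: 21 {[(2R)-2-[(2R,4S)-5-bromo-2-ethoxy-3,4-dihydro-2H-pyran-4-yl]-3-methylidene-6-(2-methyl-1,3-dioxolan-2-yl)hexyl]oxy}triethylsilane
Product: 22 (2R)-2-[(2R,4S)-5-bromo-2-ethoxy-3,4-dihydro-2H-pyran-4-yl]-3-methylidene-6-(2-methyl-1,3-dioxolan-2-yl)hexan-1-ol
Conditions: TBAF, THF, 0 °C
Reagents that add atoms: none
Why: Fluoride removes the primary triethylsilyl ether without touching the alkenyl bromide or the acetals (desilylation); C3 epimers, if any, can be separated here.

Step 12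
Reactants: 22 (2R)-2-[(2R,4S)-5-bromo-2-ethoxy-3,4-dihydro-2H-pyran-4-yl]-3-methylidene-6-(2-methyl-1,3-dioxolan-2-yl)hexan-1-ol
Product: 23 (2R)-2-[(2R,4S)-5-bromo-2-ethoxy-3,4-dihydro-2H-pyran-4-yl]-3-methylidene-6-(2-methyl-1,3-dioxolan-2-yl)hexanal
Conditions: DMP, NaHCO3, CH2Cl2, 0 °C → rt; crude product used at once
Reagents that add atoms: none
Why: Buffered Dess–Martin oxidation gives the aldehyde under near-neutral conditions that should not epimerise C3 or move the exo-methylene into conjugation.

Step 13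
Reactants: 23 (2R)-2-[(2R,4S)-5-bromo-2-ethoxy-3,4-dihydro-2H-pyran-4-yl]-3-methylidene-6-(2-methyl-1,3-dioxolan-2-yl)hexanal
Product: 24 (2R)-2-[(2R,4S)-5-bromo-2-ethoxy-3,4-dihydro-2H-pyran-4-yl]-3-methylidene-6-(2-methyl-1,3-dioxolan-2-yl)hexanoic acid
Conditions: NaClO2, NaH2PO4, 2-methyl-2-butene, t-BuOH/H2O, 0 °C
Reagents that add atoms: sodium chlorite, [Na+].[O-]Cl=O
Why: Pinnick oxidation converts the aldehyde to the acid without epimerising C3, hypochlorite being scavenged by 2-methyl-2-butene while the bromine-deactivated enol ether and the acetals tolerate the brief, mildly acidic medium.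

Step 14
Reactants: 24 (2R)-2-[(2R,4S)-5-bromo-2-ethoxy-3,4-dihydro-2H-pyran-4-yl]-3-methylidene-6-(2-methyl-1,3-dioxolan-2-yl)hexanoic acid; 25 5,5-dimethylfuran-2(5H)-one
Product: 28 (2R,3S,4E)-4-(5,5-dimethylfuran-2(5H)-ylidene)-5-oxo-2-(6-oxohept-1-en-2-yl)-3-(2-oxoethyl)pentanoic acid (CNP0150297.1), via dilithio carboxylate 26 (not isolated), via lactol acid 27 (not isolated)
Conditions: MeLi (1.0 equiv), THF, −78 °C; t-BuLi (2.1 equiv), −78 °C; 25 (1.5 equiv), −78 °C; then 1 M aq. HCl, THF, 0 °C → rt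
Reagents that add atoms: water, O
Why: Parham-type bromine–lithium exchange on the lithium carboxylate gives the C5 vinyllithium, which adds to the lactone carbonyl (conjugate addition is hindered by the adjacent quaternary carbon); in acid the lactol ionises to an oxocarbenium that water captures at pyran C6, so that the pyran opens to both aldehydes, the ketal falls and the push–pull exocyclic alkene settles as the more stable E isomer with the bulky C4 next to the ring oxygen (no new stereocentre).

Compound list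
1 | but-2-yne-1,4-diol | OCC#CCO | starting material
2 | 4-[(tert-butyldimethylsilyl)oxy]but-2-yn-1-ol | CC(C)(C)[Si](C)(C)OCC#CCO | intermediate
3 | sodium alkenylaluminate (five-membered oxaaluminacycle, Al on the carbon bearing CH2OTBS) | COCCO[Al-]1(OCCOC)OCC=C1CO[Si](C)(C)C(C)(C)C.[Na+] | intermediate
4 | (Z)-4-[(tert-butyldimethylsilyl)oxy]-3-iodobut-2-en-1-ol | CC(C)(C)[Si](C)(C)OC/C(I)=C/CO | intermediate
5 | 2-(3-chloropropyl)-2-methyl-1,3-dioxolane | CC1(CCCCl)OCCO1 | starting material
6 | [3-(2-methyl-1,3-dioxolan-2-yl)propyl]magnesium chloride | CC1(CCC[Mg]Cl)OCCO1 | intermediate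
7 | [3-(2-methyl-1,3-dioxolan-2-yl)propyl]zinc chloride | CC1(CCC[Zn]Cl)OCCO1 | intermediate
8 | (E)-3-{[(tert-butyldimethylsilyl)oxy]methyl}-6-(2-methyl-1,3-dioxolan-2-yl)hex-2-en-1-ol | CC(C)(C)[Si](C)(C)OC/C(CCCC1(C)OCCO1)=C/CO | intermediate
9 | (E)-3-{[(tert-butyldimethylsilyl)oxy]methyl}-6-(2-methyl-1,3-dioxolan-2-yl)hex-2-enal | CC(C)(C)[Si](C)(C)OC/C(CCCC1(C)OCCO1)=C/C=O | intermediate
10 | (triphenylphosphoranylidene)acetaldehyde | O=CC=P(c1ccccc1)(c1ccccc1)c1ccccc1 | starting material
11 | (2E,4E)-5-{[(tert-butyldimethylsilyl)oxy]methyl}-8-(2-methyl-1,3-dioxolan-2-yl)octa-2,4-dienal | O=C/C=C/C=C(/CO[Si](C)(C)C(C)(C)C)CCCC1(C)OCCO1 | intermediate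
12 | ethyl vinyl ether | C=COCC | starting material
13 | tert-butyl{[(E)-2-{[(2R,4S)-2-ethoxy-3,4-dihydro-2H-pyran-4-yl]methylidene}-5-(2-methyl-1,3-dioxolan-2-yl)pentyl]oxy}dimethylsilane | CC(C)(C)[Si](C)(C)OC/C(CCCC1(C)OCCO1)=C/[C@@H]2C[C@H](OCC)OC=C2 | intermediate
14 | (E)-2-{[(2R,4S)-2-ethoxy-3,4-dihydro-2H-pyran-4-yl]methylidene}-5-(2-methyl-1,3-dioxolan-2-yl)pentan-1-ol | OC/C(CCCC1(C)OCCO1)=C/[C@@H]2C[C@H](OCC)OC=C2 | intermediate
15 | tributyl(iodomethyl)stannane | CCCC[Sn](CCCC)(CCCC)CI | starting material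
16 | tributyl({[(E)-2-{[(2R,4S)-2-ethoxy-3,4-dihydro-2H-pyran-4-yl]methylidene}-5-(2-methyl-1,3-dioxolan-2-yl)pentyl]oxy}methyl)stannane | CCCC[Sn](CCCC)(CCCC)COC/C(CCCC1(C)OCCO1)=C/[C@@H]2C[C@H](OCC)OC=C2 | intermediate
17 | alkoxymethyllithium from 16 (Li in place of Bu3Sn) | [Li]COC/C(CCCC1(C)OCCO1)=C/[C@@H]2C[C@H](OCC)OC=C2 | intermediate
18 | lithium (2R)-2-[(2R,4S)-2-ethoxy-3,4-dihydro-2H-pyran-4-yl]-3-methylidene-6-(2-methyl-1,3-dioxolan-2-yl)hexan-1-olate | C=C(CCCC1(C)OCCO1)[C@H](CO[Li])[C@@H]2C[C@H](OCC)OC=C2 | intermediate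
19 | {[(2R)-2-[(2R,4S)-2-ethoxy-3,4-dihydro-2H-pyran-4-yl]-3-methylidene-6-(2-methyl-1,3-dioxolan-2-yl)hexyl]oxy}triethylsilane | C=C(CCCC1(C)OCCO1)[C@H](CO[Si](CC)(CC)CC)[C@@H]2C[C@H](OCC)OC=C2 | intermediate
20 | 5,6-dibromide of 19 (trans addition across pyran C5–C6, mixture at these two centres) | C=C(CCCC1(C)OCCO1)[C@H](CO[Si](CC)(CC)CC)[C@@H]2C[C@H](OCC)OC(Br)C2Br | intermediate
21 | {[(2R)-2-[(2R,4S)-5-bromo-2-ethoxy-3,4-dihydro-2H-pyran-4-yl]-3-methylidene-6-(2-methyl-1,3-dioxolan-2-yl)hexyl]oxy}triethylsilane | C=C(CCCC1(C)OCCO1)[C@H](CO[Si](CC)(CC)CC)[C@@H]2C[C@H](OCC)OC=C2Br | intermediate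
22 | (2R)-2-[(2R,4S)-5-bromo-2-ethoxy-3,4-dihydro-2H-pyran-4-yl]-3-methylidene-6-(2-methyl-1,3-dioxolan-2-yl)hexan-1-ol | C=C(CCCC1(C)OCCO1)[C@H](CO)[C@@H]2C[C@H](OCC)OC=C2Br | intermediate
23 | (2R)-2-[(2R,4S)-5-bromo-2-ethoxy-3,4-dihydro-2H-pyran-4-yl]-3-methylidene-6-(2-methyl-1,3-dioxolan-2-yl)hexanal | C=C(CCCC1(C)OCCO1)[C@H](C=O)[C@@H]2C[C@H](OCC)OC=C2Br | intermediate
24 | (2R)-2-[(2R,4S)-5-bromo-2-ethoxy-3,4-dihydro-2H-pyran-4-yl]-3-methylidene-6-(2-methyl-1,3-dioxolan-2-yl)hexanoic acid | C=C(CCCC1(C)OCCO1)[C@H](C(=O)O)[C@@H]2C[C@H](OCC)OC=C2Br | intermediate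
25 | 5,5-dimethylfuran-2(5H)-one | CC1(C)OC(=O)C=C1 | starting material
26 | dilithio species of 24 (lithium carboxylate, Li on pyran C5) | C=C(CCCC1(C)OCCO1)[C@H](C(=O)O[Li])[C@@H]2C[C@H](OCC)OC=C2[Li] | intermediate
27 | lactol acid: 24 with 2-hydroxy-5,5-dimethyl-2,5-dihydrofuran-2-yl in place of Br (formed as its dilithium salt, both lactol epimers, in equilibrium with the open hydroxy enone) | C=C(CCCC1(C)OCCO1)[C@H](C(=O)O)[C@@H]2C[C@H](OCC)OC=C2C3(O)OC(C)(C)C=C3 | intermediate
28 | (2R,3S,4E)-4-(5,5-dimethylfuran-2(5H)-ylidene)-5-oxo-2-(6-oxohept-1-en-2-yl)-3-(2-oxoethyl)pentanoic acid (CNP0150297.1) | C=C(CCCC(C)=O)[C@H](C(=O)O)[C@H](CC=O)/C(C=O)=C1/C=CC(C)(C)O1 | target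

Total step count: 14. Longest linear sequence: 14 steps (1 → 28); compounds 5, 10, 12, 15 and 25 enter as purchased.

Steps most likely to fail

Step 6. The extended conjugation and the cis alkyl branch of the alkenyl substituent may slow the cycloaddition and crowd the catalyst pocket, so that facial discrimination erodes or the vinyl ether oligomerises before it is consumed. Fallback: the same chromium-catalysed cycloaddition is run on a small, strongly activated enal of the established class and the side chain is appended afterwards. Setting out from ethyl vinyl ether 12 and purchased ethyl (E)-4-oxobut-2-enoate, CrCl(L)/4 Å MS should give the cis cycloadduct ethyl (2R,4R)-2-ethoxy-3,4-dihydro-2H-pyran-4-carboxylate F1. i-Bu2AlH (1 equiv, CH2Cl2, −78 °C) reduces the ester to (2R,4R)-2-ethoxy-3,4-dihydro-2H-pyran-4-carbaldehyde F2. Separately, chloride 5 alkylates the sodium salt of triethyl phosphonoacetate (NaH, NaI, DMF, 60 °C) to ethyl 2-(diethoxyphosphoryl)-5-(2-methyl-1,3-dioxolan-2-yl)pentanoate F3. Horner–Wadsworth–Emmons olefination of F2 with F3 under LiCl/DBU (MeCN, 0 °C) should give ethyl (E)-2-{[(2R,4S)-2-ethoxy-3,4-dihydro-2H-pyran-4-yl]methylidene}-5-(2-methyl-1,3-dioxolan-2-yl)pentanoate F4, and i-Bu2AlH (2.2 equiv, −78 °C) reduces F4 to allylic alcohol 14, where the route is rejoined.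

Step 9. The two groups on C4 that flank the faces of the side-chain alkene (the pyran C3 methylene and the pyran C5 methine) differ little in size, so the [2,3] shift may show poor or reversed facial selectivity at C3. Fallback: control is moved from the substrate to a chiral catalyst. Setting out from allylic alcohol 14, methyl chloroformate/pyridine gives the allylic methyl carbonate of 14 F5. CuCl (5 mol %), KOt-Bu, B2pin2 and a chiral bisphosphine (QuinoxP*, antipode matched to the C3 configuration of 19) in THF at 0 °C effect SN2'-selective boryl substitution to the secondary allylic pinacol boronate F6. Matteson homologation (BrCH2Cl, n-BuLi, THF, −78 °C → rt) inserts CH2 into the C3–B bond with retention to give the homoallylic pinacol boronate F7. NaBO3·4H2O (THF/H2O) oxidises it to (2R)-2-[(2R,4S)-2-ethoxy-3,4-dihydro-2H-pyran-4-yl]-3-methylidene-6-(2-methyl-1,3-dioxolan-2-yl)hexan-1-ol F8, and Et3SiCl/imidazole returns the route to 19.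

Step 14. The vinyllithium may be quenched by proton transfer from C3–H of the carboxylate, may attack the carboxylate, or may add in conjugate fashion to the lactone. Fallback: the C5–C bond is made at the alcohol oxidation level and the acid is introduced afterwards under buffered conditions. Setting out from silyl ether 21, t-BuLi (2 equiv, THF, −78 °C), then 25 and a pH 7 quench give the lactol triethylsilyl ether F9 (ring–chain tautomers). TBAF gives the lactol primary alcohol F10. TEMPO (cat.), NaClO2 and NaOCl (cat.) in MeCN/pH 6.7 phosphate buffer oxidise the primary alcohol to lactol acid 27, which the aqueous acid treatment of step 14 carries on to 28.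

Further compounds
F1 | step 6 | ethyl (2R,4R)-2-ethoxy-3,4-dihydro-2H-pyran-4-carboxylate (cis) | CCOC(=O)[C@@H]1C[C@H](OCC)OC=C1
F2 | step 6 | (2R,4R)-2-ethoxy-3,4-dihydro-2H-pyran-4-carbaldehyde (cis) | O=C[C@@H]1C[C@H](OCC)OC=C1
F3 | step 6 | ethyl 2-(diethoxyphosphoryl)-5-(2-methyl-1,3-dioxolan-2-yl)pentanoate (racemic) | CCOC(=O)C(CCCC1(C)OCCO1)P(=O)(OCC)OCC
F4 | step 6 | ethyl (E)-2-{[(2R,4S)-2-ethoxy-3,4-dihydro-2H-pyran-4-yl]methylidene}-5-(2-methyl-1,3-dioxolan-2-yl)pentanoate | CCOC(=O)/C(CCCC1(C)OCCO1)=C/[C@@H]2C[C@H](OCC)OC=C2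
F5 | step 9 | allylic methyl carbonate of 14 | COC(=O)OC/C(CCCC1(C)OCCO1)=C/[C@@H]2C[C@H](OCC)OC=C2
F6 | step 9 | secondary allylic pinacol boronate (Bpin on C3, exo-methylene, C3 as in 19) | C=C(CCCC1(C)OCCO1)[C@H](B3OC(C)(C)C(C)(C)O3)[C@@H]2C[C@H](OCC)OC=C2
F7 | step 9 | homoallylic pinacol boronate (CH2Bpin on C3) | C=C(CCCC1(C)OCCO1)[C@H](CB3OC(C)(C)C(C)(C)O3)[C@@H]2C[C@H](OCC)OC=C2
F8 | step 9 | (2R)-2-[(2R,4S)-2-ethoxy-3,4-dihydro-2H-pyran-4-yl]-3-methylidene-6-(2-methyl-1,3-dioxolan-2-yl)hexan-1-ol | C=C(CCCC1(C)OCCO1)[C@H](CO)[C@@H]2C[C@H](OCC)OC=C2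
F9 | step 14 | lactol triethylsilyl ether (21 with 2-hydroxy-5,5-dimethyl-2,5-dihydrofuran-2-yl in place of Br) | C=C(CCCC1(C)OCCO1)[C@H](CO[Si](CC)(CC)CC)[C@@H]2C[C@H](OCC)OC=C2C3(O)OC(C)(C)C=C3
F10 | step 14 | lactol primary alcohol (F9 without the silyl group) | C=C(CCCC1(C)OCCO1)[C@H](CO)[C@@H]2C[C@H](OCC)OC=C2C3(O)OC(C)(C)C=C3
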